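**Retrosynthetic overview**
1. The 4'-phenol is unmasked last from an arylboronate (C–B to C–O). Ring B therefore carries no donor group while the C-2 ether could ionise.
2. Key disconnection: O1–C8a, C8–C8a and C4a–C5 are cut together, opening rings C and A at once. This gives an acyclic (S)-β-hydroxy bromoynone (C2–C3–C4–C4a–C8a) and a Brassard-type diene (C5–C8) that already carries the 7-OMe and prenyl groups.
3. Ring order going forward: ring B is bought. Ring C closes first (6-endo-dig O-cyclisation) and ring A second (vinylogous substitution, then Claisen-type aromatisation), both in one flask.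
4. C-2 is set by an enamine-catalysed aldol of the boryl benzaldehyde with a silyl ynone, and its C–O bond is never broken afterwards.
5. The diene comes from methyl acetoacetate and prenyl bromide (gamma-alkylation, methyl enol ether, silyl ketene acetal).

Assumption: the stereocentre in the given SMILES is read as (2S).

**Step 1**
Reactants: 1 methyl acetoacetate; 2 prenyl bromide (1-bromo-3-methylbut-2-ene)
Product: 3 methyl 7-methyl-3-oxooct-6-enoate
Conditions: NaH (1.1 equiv), THF, 0 °C; n-BuLi (1.05 equiv), 0 °C; 2 (1.0 equiv), 0 °C to rt; aq HCl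
Reagents that add atoms: none
Why: Weiler dianion alkylation, in which the more basic terminal (gamma) carbanion of the acetoacetate dianion displaces the allylic bromide by SN2, so the prenyl group sits on the carbon that becomes C-8.

**Step 2**
Reactants: 3 methyl 7-methyl-3-oxooct-6-enoate
Product: 4 methyl (2E)-3-methoxy-7-methylocta-2,6-dienoate
Conditions: HC(OMe)3 (3 equiv), p-TsOH·H2O (2 mol %), MeOH, 40 °C; distil
Reagents that add atoms: trimethyl orthoformate, COC(OC)OC
Why: Acid-catalysed ketalisation and loss of methanol (orthoester enol-ether formation) gives the conjugated, thermodynamically preferred E β-methoxy enoate, which installs the future 7-OMe group and holds the ester cis to the chain as the later ring closure needs, while the mild acid leaves the trisubstituted alkene alone.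

**Step 3**
Reactants: 4 methyl (2E)-3-methoxy-7-methylocta-2,6-dienoate
Product: 5 [(1,3-dimethoxy-7-methylocta-1,3,6-trien-1-yl)oxy]trimethylsilane (Brassard-type diene, mixture of double-bond isomers)
Conditions: LiN(iPr)2 (1.1 equiv), THF, −78 °C; Me3SiCl (1.3 equiv), −78 °C to rt; pentane, filter, use crude
Reagents that add atoms: chlorotrimethylsilane, C[Si](C)(C)Cl
Why: Kinetic gamma-deprotonation of a β-methoxy enoate followed by O-silylation of the lithium dienolate is the standard Brassard diene synthesis and gives a silyl ketene acetal that is nucleophilic at its terminal, prenyl-bearing carbon.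

**Step 4**
Reactants: 6 4-(4,4,5,5-tetramethyl-1,3,2-dioxaborolan-2-yl)benzaldehyde; 7 4-(trimethylsilyl)but-3-yn-2-one
Product: 8 (5S)-5-hydroxy-5-[4-(4,4,5,5-tetramethyl-1,3,2-dioxaborolan-2-yl)phenyl]-1-(trimethylsilyl)pent-1-yn-3-one
Conditions: (2R)-N-tosylpyrrolidine-2-carboxamide (from D-proline, 20 mol %), 7 (3 equiv), H2O (1 equiv), CH2Cl2, 4 °C, 72 h
Reagents that add atoms: none
Why: Enamine-catalysed direct aldol reaction of a methyl ynone through a List–Houk transition state, in which the D-proline-derived catalyst forms the terminal enamine and its acidic N–H binds the aldehyde so that the Si face is attacked, setting the (S)-carbinol that becomes C-2.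

**Step 5**
Reactants: 8 (5S)-5-hydroxy-5-[4-(4,4,5,5-tetramethyl-1,3,2-dioxaborolan-2-yl)phenyl]-1-(trimethylsilyl)pent-1-yn-3-one
Product: 9 (5S)-1-bromo-5-hydroxy-5-[4-(4,4,5,5-tetramethyl-1,3,2-dioxaborolan-2-yl)phenyl]pent-1-yn-3-one
Conditions: NBS (1.1 equiv), AgNO3 (10 mol %), acetone, rt, dark, 1 h; short silica plug
Reagents that add atoms: N-bromosuccinimide, O=C1CCC(=O)N1Br
Why: Silver-catalysed bromodesilylation (electrophilic ipso-substitution of an alkynylsilane via the silver acetylide) exchanges SiMe3 for Br at room temperature without touching the carbinol stereocentre, the ketone or the electron-neutral arylboronate.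

**Step 6**
Reactants: 9 (5S)-1-bromo-5-hydroxy-5-[4-(4,4,5,5-tetramethyl-1,3,2-dioxaborolan-2-yl)phenyl]pent-1-yn-3-one; 5 [(1,3-dimethoxy-7-methylocta-1,3,6-trien-1-yl)oxy]trimethylsilane
Product: 12 (2S)-5-hydroxy-7-methoxy-8-(3-methylbut-2-en-1-yl)-2-[4-(4,4,5,5-tetramethyl-1,3,2-dioxaborolan-2-yl)phenyl]-2,3-dihydro-4H-chromen-4-one, via bromodihydropyranone 10 (not isolated), via pyranonyl dienoate 11 (not isolated)
Conditions: AgOSO2CF3 (5 mol %), CH2Cl2, 0 °C, 30 min; then 5 (1.5 equiv), 2,6-di-tert-butylpyridine (0.2 equiv), −78 to 0 °C; then DBU (1.6 equiv), 0 °C, 30 min; AcOH quench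
Reagents that add atoms: none
Why: Proposed new method: AgOSO2CF3 activates the bromoynone for the 6-endo-dig attack of the carbinol oxygen that is known for β-hydroxy ynones and so closes ring C as the vinylogous acyl bromide 10, whose C–Br carbon is then attacked by the terminal carbon of the Brassard-type diene 5 (vinylogous Mukaiyama addition–elimination, bromide leaving with help from the ring oxygen so that O-1 stays on C-8a next to the prenyl-bearing carbon), and DBU finally removes the doubly vinylogous C–H of 11 so that C-4a attacks the cis ester in a Dieckmann (polyketide Claisen-type) closure whose dienone tautomerises to aromatic ring A, the closest known reaction types being the annulation of Brassard dienes with halo-enones or haloquinones and the biomimetic cyclisation of tetraketide esters to acylphloroglucinols, while the transient stereocentre of 11 vanishes on aromatisation and C-2 keeps its configuration because its C–O bond is never broken and the boryl-substituted ring B cannot assist ionisation.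

**Step 7**
Reactants: 12 (2S)-5-hydroxy-7-methoxy-8-(3-methylbut-2-en-1-yl)-2-[4-(4,4,5,5-tetramethyl-1,3,2-dioxaborolan-2-yl)phenyl]-2,3-dihydro-4H-chromen-4-one
Product: 13 Mundulea flavanone B, (2S)-5-hydroxy-2-(4-hydroxyphenyl)-7-methoxy-8-(3-methylbut-2-en-1-yl)-2,3-dihydro-4H-chromen-4-one
Conditions: 30 % aq H2O2 (3 equiv), THF / NaH2PO4–Na2HPO4 buffer (pH 7.4), 0 °C to rt, 1 h; Na2S2O3
Reagents that add atoms: hydrogen peroxide, OO
Why: Arylboronate oxidation (hydroperoxide ate complex, then 1,2-aryl shift from boron to oxygen) unmasks the 4'-phenol at neutral pH, where the prenyl alkene is inert, no Dakin-type cleavage occurs and the flavanone does not open to the chalcone, so C-2 stays (S).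

**Compound list**
1 | methyl acetoacetate | COC(=O)CC(C)=O | starting material
2 | prenyl bromide (1-bromo-3-methylbut-2-ene) | CC(C)=CCBr | starting material
3 | methyl 7-methyl-3-oxooct-6-enoate | COC(=O)CC(=O)CCC=C(C)C | intermediate
4 | methyl (2E)-3-methoxy-7-methylocta-2,6-dienoate | COC(=O)/C=C(/OC)CCC=C(C)C | intermediate
5 | [(1,3-dimethoxy-7-methylocta-1,3,6-trien-1-yl)oxy]trimethylsilane (double-bond isomers, both lost later) | COC(O[Si](C)(C)C)=CC(OC)=CCC=C(C)C | intermediate
6 | 4-(4,4,5,5-tetramethyl-1,3,2-dioxaborolan-2-yl)benzaldehyde | O=Cc1ccc(cc1)B1OC(C)(C)C(C)(C)O1 | starting material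
7 | 4-(trimethylsilyl)but-3-yn-2-one | CC(=O)C#C[Si](C)(C)C | starting material
8 | (5S)-5-hydroxy-5-[4-(4,4,5,5-tetramethyl-1,3,2-dioxaborolan-2-yl)phenyl]-1-(trimethylsilyl)pent-1-yn-3-one | O[C@@H](CC(=O)C#C[Si](C)(C)C)c1ccc(cc1)B1OC(C)(C)C(C)(C)O1 | intermediate
9 | (5S)-1-bromo-5-hydroxy-5-[4-(4,4,5,5-tetramethyl-1,3,2-dioxaborolan-2-yl)phenyl]pent-1-yn-3-one | O[C@@H](CC(=O)C#CBr)c1ccc(cc1)B1OC(C)(C)C(C)(C)O1 | intermediate
10 | (2S)-6-bromo-2-[4-(4,4,5,5-tetramethyl-1,3,2-dioxaborolan-2-yl)phenyl]-2,3-dihydro-4H-pyran-4-one | BrC1=CC(=O)C[C@@H](c2ccc(cc2)B2OC(C)(C)C(C)(C)O2)O1 | intermediate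
11 | methyl (2E)-3-methoxy-7-methyl-4-{(2S)-4-oxo-2-[4-(4,4,5,5-tetramethyl-1,3,2-dioxaborolan-2-yl)phenyl]-3,4-dihydro-2H-pyran-6-yl}octa-2,6-dienoate (both C-4 epimers) | COC(=O)/C=C(/OC)C(CC=C(C)C)C1=CC(=O)C[C@@H](c2ccc(cc2)B2OC(C)(C)C(C)(C)O2)O1 | intermediate
12 | (2S)-5-hydroxy-7-methoxy-8-(3-methylbut-2-en-1-yl)-2-[4-(4,4,5,5-tetramethyl-1,3,2-dioxaborolan-2-yl)phenyl]-2,3-dihydro-4H-chromen-4-one | COc1cc(O)c2c(c1CC=C(C)C)O[C@H](c1ccc(cc1)B1OC(C)(C)C(C)(C)O1)CC2=O | intermediate
13 | Mundulea flavanone B | COc1cc(O)c2c(c1CC=C(C)C)O[C@H](c1ccc(O)cc1)CC2=O | target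

**Total step count:** 7.
**Longest linear sequence:** 5 steps (1 → 3 → 4 → 5 → 12 → 13). The branch 6 + 7 → 8 → 9 joins at step 6.

**Steps most likely to fail, and fallbacks**

Step 6 carries the most risk. Bromopyranone 10 may hydrolyse, diene 5 may be consumed by bromine transfer, or cycloaddition onto uncyclised 9 may end in an aryl bromide.
- The fallback sets out from 9 and 4 and comes back at 12.
- The carbinol of 9 is silylated (Et3SiOSO2CF3, 2,6-lutidine) to (5S)-1-bromo-5-[4-(4,4,5,5-tetramethyl-1,3,2-dioxaborolan-2-yl)phenyl]-5-(triethylsilyloxy)pent-1-yn-3-one F1.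
- The lithium dienolate of 4 (LiN(iPr)2, THF–DMPU, −78 °C) is then alkynylated at its gamma carbon by conjugate addition–elimination on the bromoalkyne. This gives the isolable acyclic methyl (2E)-3-methoxy-7-methyl-4-{(5S)-3-oxo-5-[4-(4,4,5,5-tetramethyl-1,3,2-dioxaborolan-2-yl)phenyl]-5-(triethylsilyloxy)pent-1-yn-1-yl}octa-2,6-dienoate F2.
- Et3N·3HF followed by Et3N frees the carbinol. It adds to the ynone (oxa-Michael) to give 11, which undergoes the same Dieckmann aromatisation to 12.

Step 4 may fail because the secondary-amine catalyst can add to the ynone, and the aldehyde is only moderately activated.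
- The fallback sets out from 7 and 6 and comes back at 8.
- Ynone 7 is converted (Me3SiOSO2CF3, Et3N) into trimethyl{[4-(trimethylsilyl)but-1-en-3-yn-2-yl]oxy}silane F3.
- F3 is added to 6 in a Mukaiyama aldol reaction under SiCl4 activated by a chiral binaphthyl bisphosphoramide (Lewis-base-activated Lewis acid catalysis). The catalyst antipode that gives the (S)-carbinol is used, so no amine ever meets the ynone.

Step 5 may fail because the β-hydroxy bromoynone is fragile, and silver with NBS could attack the boronate or the benzylic alcohol.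
- The fallback sets out from 7 and 6 and comes back at 9.
- The halogen is installed before the stereocentre: 7 is bromodesilylated (NBS, AgNO3) to 4-bromobut-3-yn-2-one F4.
- The boron enolate of F4 (Ipc2BCl of the antipode giving the (S)-aldol, iPr2NEt, −78 °C) is added to 6 in a reagent-controlled aldol reaction.
- A non-oxidative diethanolamine work-up follows, and the material is recrystallised to raise the enantiomeric purity.

**Further compounds**
F1 | step 6 | (5S)-1-bromo-5-[4-(4,4,5,5-tetramethyl-1,3,2-dioxaborolan-2-yl)phenyl]-5-(triethylsilyloxy)pent-1-yn-3-one | CC[Si](CC)(CC)O[C@@H](CC(=O)C#CBr)c1ccc(cc1)B1OC(C)(C)C(C)(C)O1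
F2 | step 6 | methyl (2E)-3-methoxy-7-methyl-4-{(5S)-3-oxo-5-[4-(4,4,5,5-tetramethyl-1,3,2-dioxaborolan-2-yl)phenyl]-5-(triethylsilyloxy)pent-1-yn-1-yl}octa-2,6-dienoate | COC(=O)/C=C(/OC)C(CC=C(C)C)C#CC(=O)C[C@H](O[Si](CC)(CC)CC)c1ccc(cc1)B1OC(C)(C)C(C)(C)O1
F3 | step 4 | trimethyl{[4-(trimethylsilyl)but-1-en-3-yn-2-yl]oxy}silane | C=C(O[Si](C)(C)C)C#C[Si](C)(C)C
F4 | step 5 | 4-bromobut-3-yn-2-one | CC(=O)C#CBr
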